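**Retrosynthetic overview** (macrolide numbering: C1 = lactone C=O, round the ring to C13, the carbinol carbon bearing ethyl)
1. The 14-membered lactone, the only ring of the target, is closed at C5–C6 by a nickel-catalysed reductive radical coupling of a 2,2-disubstituted oxirane (opened in the flask to a primary C5 iodide/radical) with a (Z)-alkenyl iodide at C6. The same event unmasks the C4 tertiary alcohol, whose configuration is stored in the oxirane by a Sharpless epoxidation.
2. C2–C3 comes from an aldol of the C13 propanoate with the epoxy aldehyde; C3 is oxidised after ring closure and C2 then settles under thermodynamic control.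
3. C6=C7 comes from a Stork–Zhao iodo-olefination; C9–C10 from a nickel cross-electrophile coupling of a 2-chloro-1,3-diene with (2R)-3-bromo-2-methylpropan-1-ol (source of C8).
4. C10–C13 comes from anti-carbomagnesiation of (3S)-pent-1-yn-3-ol (source of C13 and of the Z C11=C12 bond) followed by Kumada coupling with 1,1-dichloroethene.
5. Ring order: the oxirane is made first (step 2) and is consumed when the 14-membered ring is closed (step 10).

Assumption: (3S)-pent-1-yn-3-ol and (2R)-3-bromo-2-methylpropan-1-ol are bought as single enantiomers, and the C2 methyl centre between the two carbonyl groups of the target is the thermodynamically preferred epimer of this ring.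

**Step 1**
Reactants: 1 2-methylidenepropane-1,3-diol
Product: 2 2-({[tert-butyl(dimethyl)silyl]oxy}methyl)prop-2-en-1-ol
Conditions: NaH (1.0 equiv), THF, 0 °C to rt; then TBSCl (1.0 equiv)
Reagents that add atoms: tert-butyl(chloro)dimethylsilane (TBSCl), CC(C)(C)[Si](C)(C)Cl
Why: The sparingly soluble mono-sodium alkoxide of the symmetric diol is silylated once (mono-O-silylation of a symmetric diol), and no stereocentre is formed.

**Step 2**
Reactants: 2 2-({[tert-butyl(dimethyl)silyl]oxy}methyl)prop-2-en-1-ol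
Product: 3 [(2S)-2-({[tert-butyl(dimethyl)silyl]oxy}methyl)oxiran-2-yl]methanol
Conditions: Ti(OiPr)4 (10 mol%), L-(+)-diethyl tartrate (12 mol%), t-BuOOH (2 equiv), 4 Å MS, CH2Cl2, −20 °C
Reagents that add atoms: tert-butyl hydroperoxide, CC(C)(C)OO
Why: Sharpless asymmetric epoxidation of a 2-substituted primary allylic alcohol, in which the L-(+)-tartrate ligand directs oxygen to the face that gives the (S)-oxirane and so sets the future C4 centre (free CH2OH becomes C3, oxirane CH2 becomes C5, silyloxymethyl becomes the CH2OH of the target).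

**Step 3**
Reactants: 3 [(2S)-2-({[tert-butyl(dimethyl)silyl]oxy}methyl)oxiran-2-yl]methanol
Product: 4 (2S)-2-({[tert-butyl(dimethyl)silyl]oxy}methyl)oxirane-2-carbaldehyde
Conditions: TEMPO (10 mol%), PhI(OAc)2 (1.2 equiv), CH2Cl2, rt
Reagents that add atoms: none
Why: Oxoammonium (TEMPO) oxidation of the primary alcohol stops at the aldehyde, and the fully substituted α-carbon cannot epimerise.

**Step 4**
Reactants: 5 (3S)-pent-1-yn-3-ol; 6 1,1-dichloroethene
Product: 8 (3S,4Z)-6-chloro-4-methylhepta-4,6-dien-3-ol, via magnesium chelate 7 (not isolated)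
Conditions: MeMgBr (2.3 equiv), CuI (10 mol%), Et2O/THF, −10 °C to rt; then Pd(PPh3)4 (5 mol%), 6 (8 equiv), 45 °C; aq. NH4Cl
Reagents that add atoms: methylmagnesium bromide, C[Mg]Br
Why: Duboudin-type copper-catalysed anti-carbomagnesiation of the propargylic alkoxide puts methyl on C12 and magnesium on C11 cis to the carbinol carbon (chelate 7), and Kumada mono-coupling of this alkenylmagnesium with excess 1,1-dichloroethene proceeds with retention to give the Z 2-chloro-1,3-diene, while C13 is carried unchanged from 5.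

**Step 5**
Reactants: 8 (3S,4Z)-6-chloro-4-methylhepta-4,6-dien-3-ol; 9 (2R)-3-bromo-2-methylpropan-1-ol
Product: 10 (2S,5Z,7S)-2,6-dimethyl-4-methylidenenon-5-ene-1,7-diol
Conditions: NiI2 (10 mol%), 4,4′-di-tert-butyl-2,2′-bipyridine (10 mol%), NaI (0.5 equiv), pyridine (10 mol%), Mn powder (2.5 equiv), DMPU, 60 °C; 9 (1.5 equiv)
Reagents that add atoms: none
Why: Nickel-catalysed cross-electrophile coupling in which the chloroprene-type C–Cl bond adds to zerovalent nickel and the primary bromide (through its iodide) gives a C9 radical that is captured at nickel, so C9–C10 forms with both hydroxyls free and the C8 centre of 9 untouched.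

**Step 6**
Reactants: 10 (2S,5Z,7S)-2,6-dimethyl-4-methylidenenon-5-ene-1,7-diol
Product: 11 (2S,5Z,7S)-7-hydroxy-2,6-dimethyl-4-methylidenenon-5-enal
Conditions: TEMPO (10 mol%), PhI(OAc)2 (1.1 equiv), CH2Cl2, 0 °C to rt
Reagents that add atoms: none
Why: TEMPO/PhI(OAc)2 oxidises the unhindered primary alcohol much faster than the hindered secondary allylic one, and the non-basic medium leaves the α-methyl aldehyde centre intact.

**Step 7**
Reactants: 11 (2S,5Z,7S)-7-hydroxy-2,6-dimethyl-4-methylidenenon-5-enal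
Product: 12 (3S,4Z,8S,9Z)-10-iodo-4,8-dimethyl-6-methylideneundeca-4,9-dien-3-ol
Conditions: EtPPh3I (3.2 equiv), n-BuLi, THF, rt; I2, −78 °C; NaHMDS, −20 °C; then 11, −78 to −20 °C
Reagents that add atoms: ethyltriphenylphosphonium iodide, CC[P+](c1ccccc1)(c1ccccc1)c1ccccc1.[I-]; iodine, II
Why: Stork–Zhao olefination with the α-iodo ylide gives the Z 2-iodoalkene (iodine cis to C8) under kinetic control, with excess ylide covering the free hydroxyl.

**Step 8**
Reactants: 12 (3S,4Z,8S,9Z)-10-iodo-4,8-dimethyl-6-methylideneundeca-4,9-dien-3-ol; 13 propanoyl chloride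
Product: 14 (3S,4Z,8S,9Z)-10-iodo-4,8-dimethyl-6-methylideneundeca-4,9-dien-3-yl propanoate
Conditions: 13 (1.5 equiv), pyridine, DMAP (5 mol%), CH2Cl2, 0 °C
Reagents that add atoms: none
Why: DMAP-catalysed O-acylation of the secondary alcohol installs C1–C2 without touching any stereocentre.

**Step 9**
Reactants: 14 (3S,4Z,8S,9Z)-10-iodo-4,8-dimethyl-6-methylideneundeca-4,9-dien-3-yl propanoate; 4 (2S)-2-({[tert-butyl(dimethyl)silyl]oxy}methyl)oxirane-2-carbaldehyde
Product: 16 (3S,4Z,8S,9Z)-10-iodo-4,8-dimethyl-6-methylideneundeca-4,9-dien-3-yl 3-[(2S)-2-({[tert-butyl(dimethyl)silyl]oxy}methyl)oxiran-2-yl]-3-hydroxy-2-methylpropanoate, via lithium enolate 15 (not isolated)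
Conditions: LDA (1.1 equiv), THF, −78 °C; then 4 (1.2 equiv), −78 °C; aq. NH4Cl at −78 °C
Reagents that add atoms: none
Why: Lithium ester enolate aldol addition to the non-enolisable epoxy aldehyde, kept at −78 °C to avoid Ireland–Claisen and Payne rearrangements, forms C2–C3 as an epimer mixture that is erased (C3) or equilibrated (C2) in step 11.

**Step 10**
Reactants: 16 (3S,4Z,8S,9Z)-10-iodo-4,8-dimethyl-6-methylideneundeca-4,9-dien-3-yl 3-[(2S)-2-({[tert-butyl(dimethyl)silyl]oxy}methyl)oxiran-2-yl]-3-hydroxy-2-methylpropanoate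
Product: 18 (5S,7Z,9S,12Z,14S)-5-({[tert-butyl(dimethyl)silyl]oxy}methyl)-14-ethyl-4,5-dihydroxy-3,7,9,13-tetramethyl-11-methylidene-1-oxacyclotetradeca-7,12-dien-2-one, via iodohydrin 17 (not isolated)
Conditions: NiCl2(DME) (30 mol%), 2,2′-bipyridine (30 mol%), NaI (1 equiv), Et3N·HCl (1.5 equiv), Mn powder (6 equiv), DMPU, rt; 16 added over 16 h to 2 mM
Reagents that add atoms: none
Why: Proposed new method: Et3N·HCl/NaI opens the oxirane at its CH2 to iodohydrin 17, zerovalent nickel inserts into the alkenyl C–I bond, iodine-atom abstraction from the CH2–I group gives a primary C5 radical that is captured at nickel, and reductive elimination closes the 14-membered ring at C5–C6 with retention of the Z alkene and of C4 (its C–O bond is never broken), the closest known reactions being the nickel/iodide co-catalysed reductive coupling of epoxides with aryl and alkenyl halides and nickel-catalysed alkyl/alkenyl cross-electrophile coupling.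

**Step 11**
Reactants: 18 (5S,7Z,9S,12Z,14S)-5-({[tert-butyl(dimethyl)silyl]oxy}methyl)-14-ethyl-4,5-dihydroxy-3,7,9,13-tetramethyl-11-methylidene-1-oxacyclotetradeca-7,12-dien-2-one
Product: 19 (3R,5S,7Z,9S,12Z,14S)-5-({[tert-butyl(dimethyl)silyl]oxy}methyl)-14-ethyl-5-hydroxy-3,7,9,13-tetramethyl-11-methylidene-1-oxacyclotetradeca-7,12-diene-2,4-dione
Conditions: Dess–Martin periodinane (1.5 equiv), pyridine (5 equiv), CH2Cl2, 0 °C to rt
Reagents that add atoms: none
Why: Dess–Martin oxidation converts the secondary alcohol next to the tertiary one into the ketone, which removes the C3 epimers and makes C2 acidic so that it equilibrates through the enol to the more stable (3R) epimer (thermodynamic control).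

**Step 12**
Reactants: 19 (3R,5S,7Z,9S,12Z,14S)-5-({[tert-butyl(dimethyl)silyl]oxy}methyl)-14-ethyl-5-hydroxy-3,7,9,13-tetramethyl-11-methylidene-1-oxacyclotetradeca-7,12-diene-2,4-dione
Product: 20 (3R,5S,7Z,9S,12Z,14S)-14-ethyl-5-hydroxy-5-(hydroxymethyl)-3,7,9,13-tetramethyl-11-methylidene-1-oxacyclotetradeca-7,12-diene-2,4-dione
Conditions: HF·pyridine, pyridine, THF, 0 °C to rt
Reagents that add atoms: none
Why: Buffered fluoride cleavage of the primary silyl ether (desilylation) is weakly acidic, so the tertiary hydroxyl is not driven by base to attack the lactone carbonyl and no stereocentre is touched.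

**Compound list**
1 | 2-methylidenepropane-1,3-diol | C=C(CO)CO | starting material
2 | 2-({[tert-butyl(dimethyl)silyl]oxy}methyl)prop-2-en-1-ol | C=C(CO)CO[Si](C)(C)C(C)(C)C | intermediate
3 | [(2S)-2-({[tert-butyl(dimethyl)silyl]oxy}methyl)oxiran-2-yl]methanol | OC[C@@]1(CO[Si](C)(C)C(C)(C)C)CO1 | intermediate
4 | (2S)-2-({[tert-butyl(dimethyl)silyl]oxy}methyl)oxirane-2-carbaldehyde | O=C[C@@]1(CO[Si](C)(C)C(C)(C)C)CO1 | intermediate
5 | (3S)-pent-1-yn-3-ol | C#C[C@H](CC)O | starting material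
6 | 1,1-dichloroethene | C=C(Cl)Cl | starting material
7 | (5S)-5-ethyl-4-methyl-2,5-dihydro-1,2-oxamagnesole (magnesium chelate) | CC[C@@H]1O[Mg]C=C1C | intermediate
8 | (3S,4Z)-6-chloro-4-methylhepta-4,6-dien-3-ol | C=C(Cl)/C=C(/C)[C@H](CC)O | intermediate
9 | (2R)-3-bromo-2-methylpropan-1-ol | OC[C@@H](C)CBr | starting material
10 | (2S,5Z,7S)-2,6-dimethyl-4-methylidenenon-5-ene-1,7-diol | OC[C@@H](C)CC(=C)/C=C(/C)[C@H](CC)O | intermediate
11 | (2S,5Z,7S)-7-hydroxy-2,6-dimethyl-4-methylidenenon-5-enal | O=C[C@@H](C)CC(=C)/C=C(/C)[C@H](CC)O | intermediate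
12 | (3S,4Z,8S,9Z)-10-iodo-4,8-dimethyl-6-methylideneundeca-4,9-dien-3-ol | C/C(I)=C/[C@@H](C)CC(=C)/C=C(/C)[C@H](CC)O | intermediate
13 | propanoyl chloride | CCC(=O)Cl | starting material
14 | (3S,4Z,8S,9Z)-10-iodo-4,8-dimethyl-6-methylideneundeca-4,9-dien-3-yl propanoate | C/C(I)=C/[C@@H](C)CC(=C)/C=C(/C)[C@H](CC)OC(=O)CC | intermediate
15 | lithium 1-{[(3S,4Z,8S,9Z)-10-iodo-4,8-dimethyl-6-methylideneundeca-4,9-dien-3-yl]oxy}prop-1-en-1-olate (lithium enolate) | C/C(I)=C/[C@@H](C)CC(=C)/C=C(/C)[C@H](CC)OC(O[Li])=CC | intermediate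
16 | (3S,4Z,8S,9Z)-10-iodo-4,8-dimethyl-6-methylideneundeca-4,9-dien-3-yl 3-[(2S)-2-({[tert-butyl(dimethyl)silyl]oxy}methyl)oxiran-2-yl]-3-hydroxy-2-methylpropanoate (C2/C3 epimer mixture) | C/C(I)=C/[C@@H](C)CC(=C)/C=C(/C)[C@H](CC)OC(=O)C(C)C(O)[C@@]1(CO[Si](C)(C)C(C)(C)C)CO1 | intermediate
17 | (3S,4Z,8S,9Z)-10-iodo-4,8-dimethyl-6-methylideneundeca-4,9-dien-3-yl (4S)-4-({[tert-butyl(dimethyl)silyl]oxy}methyl)-3,4-dihydroxy-5-iodo-2-methylpentanoate (iodohydrin) | C/C(I)=C/[C@@H](C)CC(=C)/C=C(/C)[C@H](CC)OC(=O)C(C)C(O)[C@@](O)(CO[Si](C)(C)C(C)(C)C)CI | intermediate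
18 | (5S,7Z,9S,12Z,14S)-5-({[tert-butyl(dimethyl)silyl]oxy}methyl)-14-ethyl-4,5-dihydroxy-3,7,9,13-tetramethyl-11-methylidene-1-oxacyclotetradeca-7,12-dien-2-one (C3/C4 epimer mixture) | C=C1/C=C(/C)[C@H](CC)OC(=O)C(C)C(O)[C@@](O)(CO[Si](C)(C)C(C)(C)C)C/C(C)=C\[C@@H](C)C1 | intermediate
19 | (3R,5S,7Z,9S,12Z,14S)-5-({[tert-butyl(dimethyl)silyl]oxy}methyl)-14-ethyl-5-hydroxy-3,7,9,13-tetramethyl-11-methylidene-1-oxacyclotetradeca-7,12-diene-2,4-dione | C=C1/C=C(/C)[C@H](CC)OC(=O)[C@H](C)C(=O)[C@@](O)(CO[Si](C)(C)C(C)(C)C)C/C(C)=C\[C@@H](C)C1 | intermediate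
20 | (3R,5S,7Z,9S,12Z,14S)-14-ethyl-5-hydroxy-5-(hydroxymethyl)-3,7,9,13-tetramethyl-11-methylidene-1-oxacyclotetradeca-7,12-diene-2,4-dione | C=C1/C=C(/C)[C@H](CC)OC(=O)[C@H](C)C(=O)[C@@](O)(CO)C/C(C)=C\[C@@H](C)C1 | target

**Step count and risk**
Total steps: 12. Longest linear sequence: 9 steps (steps 4 to 12, from 5 to 20); the three-step epoxide arm (steps 1 to 3) joins at step 9.

The three steps most likely to fail:

Step 10 (ring closure). Risks are oligomerisation, reduction of the alkenyl iodide, ionisation of the allylic ester by nickel, and slow opening of the hindered oxirane. The fallback sets out from 12 and 3 and comes back at 18; it makes the C5–C6 bond between two small partners and closes the ring at C2–C3 instead. Alkenyl iodide 12 and epoxy alcohol 3 are coupled at normal concentration (NiCl2(DME), 2,2′-bipyridine, NaI, Et3N·HCl, Mn powder, DMPU, rt) to give (2R,4Z,6S,9Z,11S)-2-({[tert-butyl(dimethyl)silyl]oxy}methyl)-4,6,10-trimethyl-8-methylidenetrideca-4,9-diene-1,2,11-triol F1. TEMPO/PhI(OAc)2 oxidises its primary alcohol to (2S,4Z,6S,9Z,11S)-2-({[tert-butyl(dimethyl)silyl]oxy}methyl)-2,11-dihydroxy-4,6,10-trimethyl-8-methylidenetrideca-4,9-dienal F2. 2-Bromopropanoyl bromide and pyridine at −40 °C acylate the secondary hydroxyl to give (3S,4Z,8S,9Z,12S)-12-({[tert-butyl(dimethyl)silyl]oxy}methyl)-12-hydroxy-4,8,10-trimethyl-6-methylidene-13-oxotrideca-4,9-dien-3-yl 2-bromopropanoate F3. SmI2 in THF at −78 °C and high dilution then closes the 14-membered ring by an intramolecular samarium Reformatsky reaction to give 18, which goes on to step 11.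

Step 5 (cross-electrophile coupling of the chlorodiene). Risks are addition of the free C9 radical to the chlorodiene, sluggish activation of the C–Cl bond and hydrodehalogenation. The fallback sets out from 9 and comes back at 10; it replaces the radical coupling by a polar Kumada coupling with temporary protection. Compound 9 is silylated (TBSCl, imidazole, CH2Cl2) to [(2R)-3-bromo-2-methylpropoxy](tert-butyl)dimethylsilane F4 and converted with Mg turnings in THF into [(2R)-3-{[tert-butyl(dimethyl)silyl]oxy}-2-methylpropyl]magnesium bromide F5. This is coupled with the magnesium alkoxide of 8 (pre-formed with i-PrMgCl) under Ni(dppp)Cl2 catalysis in THF to give (3S,4Z,8S)-9-{[tert-butyl(dimethyl)silyl]oxy}-4,8-dimethyl-6-methylidenenon-4-en-3-ol F6, and Bu4NF in THF frees diol 10.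

Step 4 (one-pot carbomagnesiation and Kumada coupling). Risks are poor transmetalation of the chelated alkenylmagnesium, double coupling of 1,1-dichloroethene and consumption of the dichloride by excess MeMgBr. The fallback sets out from 5 and 9 and comes back at 10, bypassing 8 and step 5. The chelate from 5 is quenched with I2 to give (1Z,3S)-1-iodo-2-methylpent-1-en-3-ol F7. Separately, 9 is alkylated with lithium acetylide–ethylenediamine in DMSO to give (2S)-2-methylpent-4-yn-1-ol F8. Ni(dppp)Cl2-catalysed α-selective hydroalumination of F8 with i-Bu2AlH, trapped with 2-methoxy-4,4,5,5-tetramethyl-1,3,2-dioxaborolane, gives (2S)-2-methyl-4-(4,4,5,5-tetramethyl-1,3,2-dioxaborolan-2-yl)pent-4-en-1-ol F9. Suzuki coupling of F7 with F9 (Pd(dppf)Cl2, K3PO4, THF/H2O) gives diol 10 with the Z geometry retained.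

**Further compounds**
F1 | step 10 | (2R,4Z,6S,9Z,11S)-2-({[tert-butyl(dimethyl)silyl]oxy}methyl)-4,6,10-trimethyl-8-methylidenetrideca-4,9-diene-1,2,11-triol | OC[C@@](O)(CO[Si](C)(C)C(C)(C)C)C/C(C)=C\[C@@H](C)CC(=C)/C=C(/C)[C@H](CC)O
F2 | step 10 | (2S,4Z,6S,9Z,11S)-2-({[tert-butyl(dimethyl)silyl]oxy}methyl)-2,11-dihydroxy-4,6,10-trimethyl-8-methylidenetrideca-4,9-dienal | O=C[C@@](O)(CO[Si](C)(C)C(C)(C)C)C/C(C)=C\[C@@H](C)CC(=C)/C=C(/C)[C@H](CC)O
F3 | step 10 | (3S,4Z,8S,9Z,12S)-12-({[tert-butyl(dimethyl)silyl]oxy}methyl)-12-hydroxy-4,8,10-trimethyl-6-methylidene-13-oxotrideca-4,9-dien-3-yl 2-bromopropanoate | O=C[C@@](O)(CO[Si](C)(C)C(C)(C)C)C/C(C)=C\[C@@H](C)CC(=C)/C=C(/C)[C@H](CC)OC(=O)C(C)Br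
F4 | step 5 | [(2R)-3-bromo-2-methylpropoxy](tert-butyl)dimethylsilane | CC(C)(C)[Si](C)(C)OC[C@@H](C)CBr
F5 | step 5 | [(2R)-3-{[tert-butyl(dimethyl)silyl]oxy}-2-methylpropyl]magnesium bromide | CC(C)(C)[Si](C)(C)OC[C@@H](C)C[Mg]Br
F6 | step 5 | (3S,4Z,8S)-9-{[tert-butyl(dimethyl)silyl]oxy}-4,8-dimethyl-6-methylidenenon-4-en-3-ol | CC(C)(C)[Si](C)(C)OC[C@@H](C)CC(=C)/C=C(/C)[C@H](CC)O
F7 | step 4 | (1Z,3S)-1-iodo-2-methylpent-1-en-3-ol | I/C=C(/C)[C@H](CC)O
F8 | step 4 | (2S)-2-methylpent-4-yn-1-ol | OC[C@@H](C)CC#C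
F9 | step 4 | (2S)-2-methyl-4-(4,4,5,5-tetramethyl-1,3,2-dioxaborolan-2-yl)pent-4-en-1-ol | OC[C@@H](C)CC(=C)B1OC(C)(C)C(C)(C)O1
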